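**Plan**

- Numbering used throughout: C1 = ester carbinol, C2 = CH2, C3 = C(CH3)OH, C4 = CH2, C5/C6 = ring-fusion carbons (C5 bonded to C4 and C9, C6 to C7 and C10), C7 = CH2, C8/C9 = epoxide carbons (CH3 on C8), C10 = CH(i-Pr).
- Retrosynthetic cuts, in order: the aroyl–O(C1) bond; the epoxide C–O bonds (back to C8=C9); C8–CH3 (back to a C8 ketone); then C5–C6, C7–C8 and C8–C9 in one Pauson–Khand operation; then C1–C10 (allylboration), C1–C2 (vinyl addition, then cleavage) and C4–C5 (acetylide).
- Enabling feature: the cyclopentane ring C5–C6–C7–C8–C9 shares the C5–C6 edge with the seven-membered ring C1–C2–C3–C4–C5–C6–C10, and C8 lies between C7H2 and C9H. The bicycle therefore maps onto alkyne C5≡C9 + vinyl C6=C7 + CO (C8), linked by the chain C4–C3–C2–C1–C10.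
- Forward order: the open chain is built outward from C3 (C4–C5, then C2–C1, then C1–C10); both rings are closed together; methyl group, epoxide and ester follow on the bicycle.
- Stereochemistry: C3 from (S)-2-methylglycidol; C1 and C10 from a catalyst-controlled anti allylboration; C6 relayed from C10 in the cyclisation; C5 from dissolving-metal reduction (trans fusion); C8/C9 from epoxidation directed by the C3 hydroxyl.

Key step: step 10

Assumption: (S)-TRIP is taken as the catalyst enantiomer that sends an allyl pinacolboronate to the Si face of an unbranched aliphatic aldehyde; the mirror-image acid would otherwise be used.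

Step 1
Reactants: 1 (S)-2-methylglycidol; 2 trimethylsilylacetylene
Product: 3 (R)-2-methyl-5-(trimethylsilyl)pent-4-yne-1,2-diol
Conditions: 2 (3.5 equiv), n-BuLi (3.3 equiv), THF, −78 °C; add 1; BF3·OEt2 (2.2 equiv), −78 → −40 °C; aq. NH4Cl
Reagents that add atoms: none
Why: BF3-assisted alkynylation of an epoxide (Yamaguchi–Hirao type) attacks the unsubstituted carbon by SN2 after the first equivalent of acetylide has only deprotonated the hydroxyl, and since no bond to the stereocentre is touched the configuration of 1 is carried over (the descriptor becomes R through the priority change alone).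

Step 2
Reactants: 3 (R)-2-methyl-5-(trimethylsilyl)pent-4-yne-1,2-diol
Product: 5 (R)-2-methyl-2-[3-(trimethylsilyl)prop-2-yn-1-yl]oxirane, via primary tosylate 4 (not isolated)
Conditions: NaH (2.5 equiv), N-tosylimidazole (1.05 equiv), THF, 0 °C → rt
Reagents that add atoms: none
Why: One-pot sulfonylation/intramolecular Williamson etherification, in which the primary alkoxide is tosylated selectively and the tertiary alkoxide closes the oxirane by displacement at CH2, leaving the quaternary stereocentre untouched.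

Step 3
Reactants: 5 (R)-2-methyl-2-[3-(trimethylsilyl)prop-2-yn-1-yl]oxirane
Product: 6 (S)-4-methyl-7-(trimethylsilyl)hept-1-en-6-yn-4-ol
Conditions: CH2=CHMgBr (2.0 equiv), CuI (10 mol %), THF, −40 → 0 °C; aq. NH4Cl
Reagents that add atoms: vinylmagnesium bromide, C=C[Mg]Br
Why: Copper-catalysed Grignard opening of a 2,2-disubstituted terminal epoxide is an SN2 attack at the CH2 terminus, and the silyl-capped alkyne offers no acidic hydrogen to the reagent.

Step 4
Reactants: 6 (S)-4-methyl-7-(trimethylsilyl)hept-1-en-6-yn-4-ol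
Product: 7 triethyl{[(S)-4-methyl-7-(trimethylsilyl)hept-1-en-6-yn-4-yl]oxy}silane
Conditions: Et3SiOTf (1.3 equiv), 2,6-lutidine (2 equiv), CH2Cl2, −78 → 0 °C
Reagents that add atoms: triethylsilyl trifluoromethanesulfonate, CC[Si](CC)(CC)OS(=O)(=O)C(F)(F)F
Why: Silylation of a tertiary alcohol with a silyl triflate and a hindered pyridine base is standard, and it masks the hydroxyl before the β-oxygenated aldehyde is unveiled.

Step 5
Reactants: 7 triethyl{[(S)-4-methyl-7-(trimethylsilyl)hept-1-en-6-yn-4-yl]oxy}silane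
Product: 9 (R)-3-methyl-3-(triethylsilyloxy)-6-(trimethylsilyl)hex-5-ynal, via vicinal diol 8 (not isolated)
Conditions: OsO4 (2 mol %), NaIO4 (4 equiv), 2,6-lutidine (2 equiv), 1,4-dioxane/H2O 3:1, rt
Reagents that add atoms: osmium tetroxide, O=[Os](=O)(=O)=O (supplies the aldehyde oxygen; turned over by sodium periodate, [Na+].[O-]I(=O)(=O)=O)
Why: Lemieux–Johnson cleavage, in which OsO4 dihydroxylates the terminal alkene far faster than the silylalkyne and periodate cleaves the diol, while the lutidine buffer keeps the medium near neutral for the TES ether and the β-silyloxy aldehyde.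

Step 6
Reactants: 10 (E)-1-bromo-4-methylpent-2-ene
Product: 11 4,4,5,5-tetramethyl-2-[(E)-4-methylpent-2-en-1-yl]-1,3,2-dioxaborolane
Conditions: B2pin2 (1.1 equiv), Pd2(dba)3 (2.5 mol %), THF, 60 °C
Reagents that add atoms: bis(pinacolato)diboron, CC1(C)OB(OC1(C)C)B1OC(C)(C)C(C)(C)O1
Why: Palladium-catalysed Miyaura-type borylation of an allylic halide runs through a π-allyl intermediate that is borylated at the unhindered terminus with the E geometry of the syn π-allyl retained, giving the linear E allylboronate.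

Step 7
Reactants: 9 (R)-3-methyl-3-(triethylsilyloxy)-6-(trimethylsilyl)hex-5-ynal; 11 4,4,5,5-tetramethyl-2-[(E)-4-methylpent-2-en-1-yl]-1,3,2-dioxaborolane
Product: 13 (3S,4R,6R)-6-methyl-3-(propan-2-yl)-6-(triethylsilyloxy)-9-(trimethylsilyl)non-1-en-8-yn-4-ol, via pinacol borate 12 (not isolated)
Conditions: 11 (1.5 equiv), (S)-TRIP (5 mol %), 4 Å MS, PhMe, −30 °C; aq. NaHCO3
Reagents that add atoms: none
Why: Allylboration through a closed six-membered (Zimmerman–Traxler) transition state, in which the E boronate gives the anti C1/C10 pair and the chiral phosphoric acid, hydrogen-bonded to the boronate oxygen, directs attack to the Si face of the aldehyde so that C1 is R and C10 is S, the remote quaternary C3 being unable to override the catalyst.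

Step 8
Reactants: 13 (3S,4R,6R)-6-methyl-3-(propan-2-yl)-6-(triethylsilyloxy)-9-(trimethylsilyl)non-1-en-8-yn-4-ol
Product: 14 (3S,4R,6R)-4-(tert-butyldimethylsilyloxy)-6-methyl-3-(propan-2-yl)-6-(triethylsilyloxy)-9-(trimethylsilyl)non-1-en-8-yne
Conditions: t-BuMe2SiOTf (1.5 equiv), 2,6-lutidine (3 equiv), CH2Cl2, 0 °C → rt
Reagents that add atoms: tert-butyldimethylsilyl trifluoromethanesulfonate, CC(C)(C)[Si](C)(C)OS(=O)(=O)C(F)(F)F
Why: A silyl triflate is the standard reagent for silylating a hindered secondary alcohol, and the TBS ether is needed to survive the reductive triflation and Grignard coupling later.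

Step 9
Reactants: 14 (3S,4R,6R)-4-(tert-butyldimethylsilyloxy)-6-methyl-3-(propan-2-yl)-6-(triethylsilyloxy)-9-(trimethylsilyl)non-1-en-8-yne
Product: 15 (3S,4R,6R)-4-(tert-butyldimethylsilyloxy)-6-methyl-3-(propan-2-yl)-6-(triethylsilyloxy)non-1-en-8-yne
Conditions: K2CO3 (0.3 equiv), MeOH/THF, rt
Reagents that add atoms: none
Why: Carbonate-catalysed methanolysis (protodesilylation) is selective for the C(sp)–Si bond, the TBS and tertiary TES ethers being stable to these conditions.

Step 10
Reactants: 15 (3S,4R,6R)-4-(tert-butyldimethylsilyloxy)-6-methyl-3-(propan-2-yl)-6-(triethylsilyloxy)non-1-en-8-yne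
Product: 16 (5R,7R,8S,8aS)-7-(tert-butyldimethylsilyloxy)-5-methyl-8-(propan-2-yl)-5-(triethylsilyloxy)-4,5,6,7,8,8a-hexahydroazulen-2(1H)-one
Conditions: Co2(CO)8 (0.2 equiv), tetramethylthiourea (1.2 equiv), CO (1 atm), PhMe (0.005 M), 70 °C
Reagents that add atoms: carbon monoxide, [C-]#[O+]
Why: Proposed new method: under CO the terminal alkyne of 15 is taken up as its Co2(CO)6 complex, thiourea-assisted CO loss opens a site on cobalt for the vinyl group, the olefin inserts so that its substituted carbon C6 bonds to C5, and migratory insertion of CO followed by reductive elimination forges C7–C8 and C8–C9, which is the accepted Pauson–Khand pathway; the closest known reaction types are Co2(CO)8-mediated closures of 1,6- and 1,7-enynes, the isolated 1,8-enynes whose tethers are ring-constrained or geminally disubstituted, and rhodium-catalysed allenic variants that deliver bicyclo[5.3.0]decadienones, whereas an open-chain 1,8-enyne of this kind has no direct precedent. The seven-membered ring is the ring that contains the tether and is closed in the olefin-insertion event (exo with respect to the vinyl group, C5–C6 bond), and the cyclopentenone is closed immediately afterwards by the carbonylation/reductive-elimination sequence. The fully substituted C3 (Thorpe–Ingold effect), the branching at C1 and C10 and their bulky silyloxy groups are counted on to populate the folded rotamers, and high dilution under CO is meant to hold back intermolecular alkyne oligomerisation. C6, the single new stereocentre, is governed by the neighbouring C10: in the chair-like insertion geometry the isopropyl group lies pseudo-equatorial and the new C6–C7 bond forms trans to it, so that H6 ends anti to H10. Since C6 is the γ-position of the enone, a minor C6 epimer could be converged on the same, more stable trans arrangement by base equilibration through the dienolate. The selectivity the step needs is intramolecular insertion over decay of the cobalt–alkyne complex, and only the substitution of the tether secures it, which is why this step heads the list of risks.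

Step 11
Reactants: 16 (5R,7R,8S,8aS)-7-(tert-butyldimethylsilyloxy)-5-methyl-8-(propan-2-yl)-5-(triethylsilyloxy)-4,5,6,7,8,8a-hexahydroazulen-2(1H)-one
Product: 18 (3aS,5R,7R,8S,8aR)-7-(tert-butyldimethylsilyloxy)-5-methyl-8-(propan-2-yl)-5-(triethylsilyloxy)-1,3a,4,5,6,7,8,8a-octahydroazulen-2-yl trifluoromethanesulfonate, via lithium enolate 17 (not isolated)
Conditions: Li (2.5 equiv), NH3(l)/THF, t-BuOH (1.0 equiv), −78 °C; isoprene; evaporate NH3; PhNTf2 (1.5 equiv), THF, −78 → 0 °C
Reagents that add atoms: N-phenylbis(trifluoromethanesulfonimide), O=S(=O)(N(c1ccccc1)S(=O)(=O)C(F)(F)F)C(F)(F)F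
Why: Dissolving-metal (Birch-type) reduction of the enone protonates the β-carbon C5 under product-like control on the face anti to H6 (trans ring fusion, the β face being further screened by the axial C3 substituent), and the regiodefined C8–C9 lithium enolate is then trapped on oxygen by PhNTf2 (reductive enolate triflation), the silyl ethers being inert to Li/NH3.

Step 12
Reactants: 18 (3aS,5R,7R,8S,8aR)-7-(tert-butyldimethylsilyloxy)-5-methyl-8-(propan-2-yl)-5-(triethylsilyloxy)-1,3a,4,5,6,7,8,8a-octahydroazulen-2-yl trifluoromethanesulfonate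
Product: 19 (3aS,5R,7R,8S,8aR)-7-(tert-butyldimethylsilyloxy)-2,5-dimethyl-8-(propan-2-yl)-5-(triethylsilyloxy)-1,3a,4,5,6,7,8,8a-octahydroazulene
Conditions: MeMgBr (3 equiv), Fe(acac)3 (10 mol %), THF/NMP 10:1, −30 → 0 °C; aq. NH4Cl
Reagents that add atoms: methylmagnesium bromide, C[Mg]Br
Why: Iron-catalysed Kumada-type cross-coupling of an alkenyl triflate with a methyl Grignard reagent is fast at low temperature, so neither the silyl ethers nor the ring-fusion stereocentres are touched and the C8=C9 position of the olefin is fixed by the triflate.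

Step 13
Reactants: 19 (3aS,5R,7R,8S,8aR)-7-(tert-butyldimethylsilyloxy)-2,5-dimethyl-8-(propan-2-yl)-5-(triethylsilyloxy)-1,3a,4,5,6,7,8,8a-octahydroazulene
Product: 20 (3aS,5R,7R,8S,8aR)-2,5-dimethyl-8-(propan-2-yl)-1,3a,4,5,6,7,8,8a-octahydroazulene-5,7-diol
Conditions: Bu4NF (5 equiv), THF, 50 °C
Reagents that add atoms: none
Why: Fluoride-mediated desilylation removes both silyl ethers, and nothing else in 19 is sensitive to fluoride or mild base.

Step 14
Reactants: 20 (3aS,5R,7R,8S,8aR)-2,5-dimethyl-8-(propan-2-yl)-1,3a,4,5,6,7,8,8a-octahydroazulene-5,7-diol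
Product: 21 8,9-β-epoxide of diol 20 (plan numbering 1R,3R,5S,6R,8R,9S,10S; epoxide oxygen on the face of both hydroxyls, i-Pr and H6)
Conditions: VO(acac)2 (10 mol %), t-BuOOH (1.5 equiv, decane), CH2Cl2, 0 °C → rt
Reagents that add atoms: tert-butyl hydroperoxide, CC(C)(C)OO
Why: Vanadium-catalysed hydroxyl-directed epoxidation, in which the axial C3 hydroxyl sits on the β face above C5/C9 and, as a bishomoallylic ligand on vanadium, delivers oxygen to the β face of the trisubstituted C8=C9 bond (C8 R, C9 S), the resulting syn epoxy alcohol being unable to open intramolecularly because backside attack is geometrically excluded.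

Step 15
Reactants: 22 isovanillic acid
Product: 24 3-(benzyloxy)-4-methoxybenzoic acid, via benzyl ester 23 (not isolated)
Conditions: BnBr (2.3 equiv), K2CO3 (3 equiv), DMF, 60 °C; then NaOH (aq), MeOH/THF, 60 °C; HCl to pH 2
Reagents that add atoms: benzyl bromide, BrCc1ccccc1
Why: Williamson benzylation of phenol and carboxylate followed by saponification of the benzyl ester in the same pot, the aryl benzyl ether being stable to hydroxide.

Step 16
Reactants: 21 8,9-β-epoxide of diol 20; 24 3-(benzyloxy)-4-methoxybenzoic acid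
Product: 26 C1 3-(benzyloxy)-4-methoxybenzoate of epoxy diol 21, via mixed anhydride 25 (not isolated)
Conditions: 24 (1.5 equiv), 2,4,6-Cl3C6H2COCl (1.5 equiv), Et3N (3 equiv), PhMe, rt; then 21, DMAP (2 equiv), 60 °C
Reagents that add atoms: none
Why: Yamaguchi esterification, in which DMAP attacks the mixed anhydride at the less hindered aroyl carbonyl and the acylpyridinium acylates the secondary C1 hydroxyl with retention at C1, while the tertiary C3 hydroxyl is too hindered to react and the basic medium leaves the epoxide intact.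

Step 17
Reactants: 26 C1 3-(benzyloxy)-4-methoxybenzoate of epoxy diol 21
Product: 27 CNP0106636.1 (C1 3-hydroxy-4-methoxybenzoate of epoxy diol 21)
Conditions: H2 (1 atm), 10% Pd/C, EtOAc, rt
Reagents that add atoms: none
Why: Hydrogenolysis of the aryl benzyl ether over palladium, under which the non-benzylic ester C–O bond, the trisubstituted aliphatic epoxide and the tertiary alcohol are not cleaved at neutral pH and ambient pressure.

**Compound list**

1 | (S)-2-methylglycidol | C[C@]1(CO)CO1 | starting material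
2 | trimethylsilylacetylene | C#C[Si](C)(C)C | starting material
3 | (R)-2-methyl-5-(trimethylsilyl)pent-4-yne-1,2-diol | C[C@](O)(CO)CC#C[Si](C)(C)C | intermediate
4 | (R)-2-hydroxy-2-methyl-5-(trimethylsilyl)pent-4-yn-1-yl 4-methylbenzenesulfonate | C[C@](O)(COS(=O)(=O)c1ccc(C)cc1)CC#C[Si](C)(C)C | intermediate (not isolated)
5 | (R)-2-methyl-2-[3-(trimethylsilyl)prop-2-yn-1-yl]oxirane | C[C@@]1(CC#C[Si](C)(C)C)CO1 | intermediate
6 | (S)-4-methyl-7-(trimethylsilyl)hept-1-en-6-yn-4-ol | C[C@@](O)(CC#C[Si](C)(C)C)CC=C | intermediate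
7 | triethyl{[(S)-4-methyl-7-(trimethylsilyl)hept-1-en-6-yn-4-yl]oxy}silane | C[C@@](O[Si](CC)(CC)CC)(CC#C[Si](C)(C)C)CC=C | intermediate
8 | (4R)-4-methyl-4-(triethylsilyloxy)-7-(trimethylsilyl)hept-6-yne-1,2-diol (both C2 epimers) | C[C@@](O[Si](CC)(CC)CC)(CC#C[Si](C)(C)C)CC(O)CO | intermediate (not isolated)
9 | (R)-3-methyl-3-(triethylsilyloxy)-6-(trimethylsilyl)hex-5-ynal | C[C@@](O[Si](CC)(CC)CC)(CC#C[Si](C)(C)C)CC=O | intermediate
10 | (E)-1-bromo-4-methylpent-2-ene | CC(C)/C=C/CBr | starting material
11 | 4,4,5,5-tetramethyl-2-[(E)-4-methylpent-2-en-1-yl]-1,3,2-dioxaborolane | CC(C)/C=C/CB1OC(C)(C)C(C)(C)O1 | intermediate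
12 | pinacol borate ester of alcohol 13 (O–Bpin on C1) | C[Si](C)(C)C#CC[C@@](C)(O[Si](CC)(CC)CC)C[C@@H](OB1OC(C)(C)C(C)(C)O1)[C@@H](C(C)C)C=C | intermediate (not isolated)
13 | (3S,4R,6R)-6-methyl-3-(propan-2-yl)-6-(triethylsilyloxy)-9-(trimethylsilyl)non-1-en-8-yn-4-ol | C[Si](C)(C)C#CC[C@@](C)(O[Si](CC)(CC)CC)C[C@@H](O)[C@@H](C(C)C)C=C | intermediate
14 | (3S,4R,6R)-4-(tert-butyldimethylsilyloxy)-6-methyl-3-(propan-2-yl)-6-(triethylsilyloxy)-9-(trimethylsilyl)non-1-en-8-yne | C[Si](C)(C)C#CC[C@@](C)(O[Si](CC)(CC)CC)C[C@@H](O[Si](C)(C)C(C)(C)C)[C@@H](C(C)C)C=C | intermediate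
15 | (3S,4R,6R)-4-(tert-butyldimethylsilyloxy)-6-methyl-3-(propan-2-yl)-6-(triethylsilyloxy)non-1-en-8-yne | C#CC[C@@](C)(O[Si](CC)(CC)CC)C[C@@H](O[Si](C)(C)C(C)(C)C)[C@@H](C(C)C)C=C | intermediate (key-step precursor)
16 | (5R,7R,8S,8aS)-7-(tert-butyldimethylsilyloxy)-5-methyl-8-(propan-2-yl)-5-(triethylsilyloxy)-4,5,6,7,8,8a-hexahydroazulen-2(1H)-one | CC(C)(C)[Si](C)(C)O[C@@H]1C[C@](C)(O[Si](CC)(CC)CC)CC2=CC(=O)C[C@H]2[C@@H]1C(C)C | intermediate (key-step product)
17 | lithium C8–C9 enolate of the trans-fused ketone | CC(C)(C)[Si](C)(C)O[C@@H]1C[C@](C)(O[Si](CC)(CC)CC)C[C@@H]2C=C(O[Li])C[C@H]2[C@@H]1C(C)C | intermediate (not isolated)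
18 | (3aS,5R,7R,8S,8aR)-7-(tert-butyldimethylsilyloxy)-5-methyl-8-(propan-2-yl)-5-(triethylsilyloxy)-1,3a,4,5,6,7,8,8a-octahydroazulen-2-yl trifluoromethanesulfonate | CC(C)(C)[Si](C)(C)O[C@@H]1C[C@](C)(O[Si](CC)(CC)CC)C[C@@H]2C=C(OS(=O)(=O)C(F)(F)F)C[C@H]2[C@@H]1C(C)C | intermediate
19 | (3aS,5R,7R,8S,8aR)-7-(tert-butyldimethylsilyloxy)-2,5-dimethyl-8-(propan-2-yl)-5-(triethylsilyloxy)-1,3a,4,5,6,7,8,8a-octahydroazulene | CC(C)(C)[Si](C)(C)O[C@@H]1C[C@](C)(O[Si](CC)(CC)CC)C[C@@H]2C=C(C)C[C@H]2[C@@H]1C(C)C | intermediate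
20 | (3aS,5R,7R,8S,8aR)-2,5-dimethyl-8-(propan-2-yl)-1,3a,4,5,6,7,8,8a-octahydroazulene-5,7-diol | O[C@@H]1C[C@](C)(O)C[C@@H]2C=C(C)C[C@H]2[C@@H]1C(C)C | intermediate
21 | 8,9-β-epoxide of diol 20 (plan numbering 1R,3R,5S,6R,8R,9S,10S) | O[C@@H]1C[C@](C)(O)C[C@H]2[C@@H](C[C@@]3(C)O[C@@H]23)[C@@H]1C(C)C | intermediate
22 | isovanillic acid (3-hydroxy-4-methoxybenzoic acid) | COc1ccc(C(=O)O)cc1O | starting material
23 | benzyl 3-(benzyloxy)-4-methoxybenzoate | COc1ccc(C(=O)OCc2ccccc2)cc1OCc1ccccc1 | intermediate (not isolated)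
24 | 3-(benzyloxy)-4-methoxybenzoic acid | COc1ccc(C(=O)O)cc1OCc1ccccc1 | intermediate
25 | 3-(benzyloxy)-4-methoxybenzoic 2,4,6-trichlorobenzoic anhydride | COc1ccc(C(=O)OC(=O)c2c(Cl)cc(Cl)cc2Cl)cc1OCc1ccccc1 | intermediate (not isolated)
26 | C1 3-(benzyloxy)-4-methoxybenzoate of epoxy diol 21 | COc1ccc(C(=O)O[C@@H]2C[C@](C)(O)C[C@H]3[C@@H](C[C@@]4(C)O[C@@H]34)[C@@H]2C(C)C)cc1OCc1ccccc1 | intermediate
27 | CNP0106636.1, C1 3-hydroxy-4-methoxybenzoate of epoxy diol 21 | COc1ccc(C(=O)O[C@@H]2C[C@](C)(O)C[C@H]3[C@@H](C[C@@]4(C)O[C@@H]34)[C@@H]2C(C)C)cc1O | target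

**Step count**

Total: 17 steps. Longest linear sequence: 15 steps (steps 1–5, 7–14, 16, 17); steps 6 and 15 prepare the two side partners.

**Steps most likely to fail**

1. Step 10 (the step that carries the label). What may go wrong: olefin insertion into the cobalt–alkyne complex is slower than decay of the complex and than intermolecular alkyne oligomerisation, because an open five-atom tether offers little entropic help; facial control at C6 may also be incomplete. Fallback with known chemistry, setting out from aldehyde 9 and coming back at enone 16: indium-mediated Barbier addition of 1-bromo-4-methylpent-2-yne (SE2′ delivery) should give, after chromatographic separation of the C1 epimers, (4R,6R)-6-methyl-3-(propan-2-yl)-6-(triethylsilyloxy)-9-(trimethylsilyl)nona-1,2-dien-8-yn-4-ol F1. t-BuMe2SiOTf/2,6-lutidine converts it into (4R,6R)-4-(tert-butyldimethylsilyloxy)-6-methyl-3-(propan-2-yl)-6-(triethylsilyloxy)-9-(trimethylsilyl)nona-1,2-dien-8-yne F2, and K2CO3/MeOH frees the alkyne to give (4R,6R)-4-(tert-butyldimethylsilyloxy)-6-methyl-3-(propan-2-yl)-6-(triethylsilyloxy)nona-1,2-dien-8-yne F3. The rhodium-catalysed allenic Pauson–Khand reaction ([Rh(CO)2Cl]2, CO 1 atm, PhMe, 90 °C), a documented entry to bicyclo[5.3.0]decadienones that engages the terminal double bond of the allene, should close both rings to (5R,7R)-7-(tert-butyldimethylsilyloxy)-5-methyl-8-(propan-2-yl)-5-(triethylsilyloxy)-4,5,6,7-tetrahydroazulen-2(1H)-one F4. Li/NH3/t-BuOH then reduces this linear dienone in the 1,6-sense, the proton entering at C10 anti to the C1 silyloxy group, to give (5R,7R,8S)-7-(tert-butyldimethylsilyloxy)-5-methyl-8-(propan-2-yl)-5-(triethylsilyloxy)-3,4,5,6,7,8-hexahydroazulen-2(1H)-one F5, and NaOMe/MeOH moves the double bond into conjugation and equilibrates C6 to the trans arrangement, giving 16.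

2. Step 11. What may go wrong: C5 is protonated partly on the face syn to H6 (cis fusion), and proton exchange in the ammonia-derived medium quenches or isomerises the enolate before it is O-sulfonylated. Fallback, setting out from 16 and coming back at 18: the same reduction is followed by Me3SiCl/Et3N to give (3aS,5R,7R,8S,8aR)-7-(tert-butyldimethylsilyloxy)-5-methyl-8-(propan-2-yl)-5-(triethylsilyloxy)-2-(trimethylsilyloxy)-1,3a,4,5,6,7,8,8a-octahydroazulene F6, which is isolated and freed from any cis-fused isomer by chromatography. MeLi in THF then cleaves the O–Si bond to regenerate amine-free lithium enolate 17, which is triflated with PhNTf2 to give 18 (reductive silylation followed by regiospecific enolate regeneration in place of direct trapping). This fallback improves trapping and allows separation of isomers; it does not change the intrinsic facial preference of the protonation.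

3. Step 14. What may go wrong: the C3 hydroxyl fails to reach the olefin, so that oxygen is delivered unselectively or to the α face, with slow oxidation of the C1 carbinol as a side reaction. Fallback, setting out from 19 and coming back at 21: with both hydroxyls still silylated, NBS in aqueous THF should form the bromonium ion on the less screened α face and water should open it at the tertiary C8 from the β face, giving the 9α-bromo-8β-hydroxy-8,9-dihydro derivative of 19 F7. K2CO3/MeOH closes it with inversion at C9 to the bis-silyl ether of epoxy diol 21 F8, and Bu4NF removes both silyl groups to give 21 (halohydrin route, which places the epoxide on the face opposite to electrophile approach).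

**Further compounds**

F1 | step 10 | (4R,6R)-6-methyl-3-(propan-2-yl)-6-(triethylsilyloxy)-9-(trimethylsilyl)nona-1,2-dien-8-yn-4-ol | C[Si](C)(C)C#CC[C@@](C)(O[Si](CC)(CC)CC)C[C@@H](O)C(C(C)C)=C=C
F2 | step 10 | (4R,6R)-4-(tert-butyldimethylsilyloxy)-6-methyl-3-(propan-2-yl)-6-(triethylsilyloxy)-9-(trimethylsilyl)nona-1,2-dien-8-yne | C[Si](C)(C)C#CC[C@@](C)(O[Si](CC)(CC)CC)C[C@@H](O[Si](C)(C)C(C)(C)C)C(C(C)C)=C=C
F3 | step 10 | (4R,6R)-4-(tert-butyldimethylsilyloxy)-6-methyl-3-(propan-2-yl)-6-(triethylsilyloxy)nona-1,2-dien-8-yne | C#CC[C@@](C)(O[Si](CC)(CC)CC)C[C@@H](O[Si](C)(C)C(C)(C)C)C(C(C)C)=C=C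
F4 | step 10 | (5R,7R)-7-(tert-butyldimethylsilyloxy)-5-methyl-8-(propan-2-yl)-5-(triethylsilyloxy)-4,5,6,7-tetrahydroazulen-2(1H)-one | CC(C)(C)[Si](C)(C)O[C@@H]1C[C@](C)(O[Si](CC)(CC)CC)CC2=CC(=O)CC2=C1C(C)C
F5 | step 10 | (5R,7R,8S)-7-(tert-butyldimethylsilyloxy)-5-methyl-8-(propan-2-yl)-5-(triethylsilyloxy)-3,4,5,6,7,8-hexahydroazulen-2(1H)-one | CC(C)(C)[Si](C)(C)O[C@@H]1C[C@](C)(O[Si](CC)(CC)CC)CC2=C(CC(=O)C2)[C@@H]1C(C)C
F6 | step 11 | (3aS,5R,7R,8S,8aR)-7-(tert-butyldimethylsilyloxy)-5-methyl-8-(propan-2-yl)-5-(triethylsilyloxy)-2-(trimethylsilyloxy)-1,3a,4,5,6,7,8,8a-octahydroazulene | CC(C)(C)[Si](C)(C)O[C@@H]1C[C@](C)(O[Si](CC)(CC)CC)C[C@@H]2C=C(O[Si](C)(C)C)C[C@H]2[C@@H]1C(C)C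
F7 | step 14 | 9α-bromo-8β-hydroxy-8,9-dihydro derivative of 19 | CC(C)(C)[Si](C)(C)O[C@@H]1C[C@](C)(O[Si](CC)(CC)CC)C[C@@H]2[C@@H](Br)[C@](C)(O)C[C@H]2[C@@H]1C(C)C
F8 | step 14 | bis-silyl ether (C1 OTBS, C3 OTES) of epoxy diol 21 | CC(C)(C)[Si](C)(C)O[C@@H]1C[C@](C)(O[Si](CC)(CC)CC)C[C@H]2[C@@H](C[C@@]3(C)O[C@@H]23)[C@@H]1C(C)C
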